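Take the amounts first: this flask holds 0.10 M of Z and 0.100 M of X, equal charges, the symmetric case, with neither one the limiting reagent. Reckon the smaller charge over the Z charged, here 100 %, and call it the ceiling of D. Test it on the gamma run: its ceiling is 67.0 %, and its last reading of D, 59 %, stands lower. Weigh both charges exactly and add nothing, for the ceiling moves with the smaller charge. Watch D and X together: with equal charges, the points D lacks of the ceiling equal the share of X left.

| setting | gamma | epsilon | flask |
|---|---|---|---|
| Z | 0.10 M | 0.10 M | 0.10 M |
| X | 0.067 M | 0.15 M | 0.100 M |
| remark | run made earlier | run made earlier |  |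
| time |  |  | 4.0 min |

| run | time / min | D / % | G / % | Z / % |
|---|---|---|---|---|
| gamma | 0.417 | 19 | 12 | 3 |
| gamma | 0.833 | 31 | 11 | 0 |
| gamma | 1.33 | 43 | 6 | 0 |
| gamma | 1.50 | 47 | 8 | 0 |
| gamma | 2.00 | 53 | 6 | 2 |
| gamma | 2.50 | 59 | 11 | 2 |
| epsilon | 0.417 | 42 | 10 | 0 |
| epsilon | 0.833 | 70 | 3 | 2 |
| epsilon | 1.33 | 87 | 4 | 0 |
| epsilon | 1.50 | 88 | 3 | 0 |
| epsilon | 2.00 | 98 | 4 | 0 |
| epsilon | 2.50 | 99 | 1 | 0 |

(readings scatter by 1.5 percentage points)

- as a solid, counted per litre of solution: Z
- the analysis behind the earlier runs scatters by 1.5 percentage points, standard deviation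
- at the start none of Z is in solution
- G is what Z becomes in solution
- G means what is dissolved; the solid is not counted in it

- amount of D at 4.0 min, in percent of the Z charged
- concentration of G in solution at 4.0 min, in percent of saturation

The forecast gives 93 % of D and 60 % of saturation, on this ground: “I take the missing part as undissolved solid, which the analysis misses”. My ceiling stands above its D but does not produce that number.

The flask gives 89.5 % of D, with G at 3.63 % of saturation. At 4.0 min it also holds J, a paired form of G absent from the readings, at 7.25 % with each J counted as two, while Z stands at 0 %. The ceiling less D is 10 percentage points, and in this flask those points stand as J and G, with 11 % of X left.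

    2 G ⇌ J, settled at all times (K = 340 /M)
    G + X → D (k = 100 /M/min)
    Z ⇌ G, rate k3*(cs3 - [G]) while solid is left; crystals form when [G] > cs3 (solubility = 0.0900 M, k = 4.00 /min)

Now raise Z to 0.25 M at the same X: X becomes the limiting reagent and the ceiling falls to 40.0 %. That flask gives 39.8 % of D, with 0.40 % of its X left.

The earlier runs and the new flask come from a simulation from invented constants, and the scatter is random.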